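The data come from a simulation from invented constants; noise was put on by code.

E is a small charge: cE = 0.0100 M against cX = 0.050 M, so it can divert L worth at most 20.0% of the X. The J readings flatten well short of the charge, and that shortfall is larger than the share E can divert, so another sink must hold the rest. The step J + Q <-> D + Q offers one.

| flask | X | Z | E | Q | remark | time |
|---|---|---|---|---|---|---|
| theta | 0.050 M | 5.8 mM (held) | 0.010 M | 1 mol% | the very flask that is asked about, followed so far |  |
| flask | 0.050 M | 5.8 mM (held) | 0.0100 M | 1 mol% |  | 5.0 min |

theta run (percent of the X charged)

| time / min | J / % |
|---|---|
| 0.200 | 16.9 |
| 0.333 | 24.8 |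
| 0.500 | 35.2 |
| 0.833 | 46.7 |
| 1.50 | 54.2 |
| 2.50 | 54.4 |

(standard deviation of a reading: 0.5 percentage points)

- at the start none of L is dissolved
- the numbers in the tables scatter with a standard deviation of 0.5 percentage points
- steps thought possible: L + E -> G; Z <-> L; X + L + Q -> Q + J; J + Q <-> D + Q

- how much J there is at 5.0 min, in percent of the X charged
- the change that raises the amount of J at 5.0 min, in percent of the X charged most ("none" if none brings more than 2 percentage points) (green / red / violet / none)
- amount of J at 5.0 min, in percent of the X charged, after green

- green: doubling the amount of Q, all else as stated
- red: doubling the transfer coefficient of Z, all else as stated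
- violet: doubling the saturation concentration of Z, all else as stated

The reckoning here solves the curve at both ends and joins them:

late end, mean of the last two readings: 54.3%

early end, first reading over its time: 0.845 min⁻¹

join: 0.643 min

This last is the join time, the moment at which the straight line from the first reading meets the plateau as read. The asked time lies 7.78 join times out, so J at 5.0 min should be the plateau.

The weak link is that flat may not mean stopped. The last two readings differ by 0.2 percentage points, and twice the scatter of such a difference, carried forward to 5.0 min, allows a drift of 3.5 points. But the step listed for J runs both ways, so a fall through it ends at the J to D balance (thermodynamic control). Q stands on both sides of that step, so green should shorten the join time and leave the plateau in place. The commitment is therefore 54.3%, with that drift as its margin, and no gain from any change.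

The forecast gives 54.3% (53.3% to 55.3%), best none, and 54.3% after green (53.2% to 55.4%), with the words “None of them moves the equilibrium”. Its range is narrower than the margin here.

The flask gives 53.8%, best none, and 53.8% after green.

    L + E → G (k = 3.50 M⁻¹ s⁻¹)
    Z ⇌ L, rate k2*(csat - [L]) (kL = 0.350 s⁻¹)
    X + L + Q → Q + J (k = 12000 M⁻² s⁻¹)
    J + Q ⇌ D + Q, rate k4*[Q]*[J] forward; the back reaction follows from the equilibrium constant (K = 0.860, k = 38.0 M⁻¹ s⁻¹)

The half-life of J by its forward passing into D alone is 0.61 min, short against 5.0 min and close to the join time. The same flask read at 2.0 min stands 3.11 join times out, so the reckoning puts it on the plateau at 54.3%; the computed value there is 55.2%, with 4.42% of the X still present.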